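**Retrosynthetic overview**
- The target diol comes from a trans-2-aryl-2,3-dihydrobenzofuran-3-carboxylate that also carries a cinnamate ester; one hydride reduction of both esters is the last step.
- The dihydrofuran ring is the only ring that is made (both benzene rings are bought). It is closed by forming the O1–C2 bond: an enantioselective oxypalladation of a 2-hydroxystilbene, with CO/MeOH capture at C3, sets both stereocentres in one step.
- The 2-hydroxystilbene comes from a Heck union of an ortho-iodophenol (from methyl p-coumarate) and 3,4,5-trimethoxystyrene (from 3,4,5-trimethoxybenzaldehyde).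

The sense of induction of the new catalyst in step 4 cannot be known in advance; the ligand enantiomer is chosen for the required face.

The target is the trans isomer, (2R,3S). In diester 6 the same spatial arrangement is named (2R,3R), because the ester outranks C2 at C3.

**Route**

Step 1
Reactants: 1 methyl (E)-3-(4-hydroxyphenyl)prop-2-enoate (methyl p-coumarate)
Product: 2 methyl (E)-3-(4-hydroxy-3-iodophenyl)prop-2-enoate
Conditions: NIS (1.05 equiv), TsOH·H2O (10 mol%), MeCN, 0 °C to rt, dark
Reagents that add atoms: N-iodosuccinimide, O=C1CCC(=O)N1I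
Why: Electrophilic aromatic iodination; the phenol OH directs ortho (para is blocked), the ester-conjugated alkene is inert to the iodonium source, and one equivalent keeps it at mono-iodination.

Step 2
Reactants: 3 3,4,5-trimethoxybenzaldehyde
Product: 4 5-ethenyl-1,2,3-trimethoxybenzene (3,4,5-trimethoxystyrene)
Conditions: Ph3PCH3Br (1.2 equiv), KOtBu (1.2 equiv), THF, 0 °C to rt
Reagents that add atoms: methyltriphenylphosphonium bromide, C[P+](c1ccccc1)(c1ccccc1)c1ccccc1.[Br-]
Why: Wittig methylenation of a non-enolisable aromatic aldehyde with the unstabilised ylide; no stereochemistry is involved.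

Step 3
Reactants: 2 methyl (E)-3-(4-hydroxy-3-iodophenyl)prop-2-enoate; 4 5-ethenyl-1,2,3-trimethoxybenzene (1.3 equiv)
Product: 5 methyl (E)-3-{4-hydroxy-3-[(E)-2-(3,4,5-trimethoxyphenyl)ethenyl]phenyl}prop-2-enoate
Conditions: Pd(OAc)2 (5 mol%), P(o-tol)3 (10 mol%), Et3N (3 equiv), DMF, 90 °C, argon
Reagents that add atoms: none
Why: Mizoroki–Heck reaction; zerovalent palladium inserts into the C–I bond, the aryl group adds to the terminal carbon of the styrene and syn β-hydride elimination gives the E-stilbene, while the free phenol is tolerated and the electron-poor cinnamate alkene is a much slower acceptor.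

Step 4
Reactants: 5 methyl (E)-3-{4-hydroxy-3-[(E)-2-(3,4,5-trimethoxyphenyl)ethenyl]phenyl}prop-2-enoate
Product: 6 methyl (2R,3R)-5-[(E)-3-methoxy-3-oxoprop-1-en-1-yl]-2-(3,4,5-trimethoxyphenyl)-2,3-dihydro-1-benzofuran-3-carboxylate (trans)
Conditions: Pd(OCOCF3)2 (10 mol%), tBu-box (12 mol%, as the single enantiomer that gives (2R,3R)-6), p-benzoquinone (2 equiv), CO (1 atm), MeOH/CH2Cl2 1:1, −20 °C to 0 °C
Reagents that add atoms: carbon monoxide, [C-]#[O+]; methanol, CO
Why: Proposed new method: enantioselective 5-endo anti-oxypalladation/methoxycarbonylation of a 2-hydroxystilbene. The cationic divalent palladium complex of the C2-symmetric bis(oxazoline) 2,2'-(propane-2,2-diyl)bis(4-tert-butyl-4,5-dihydrooxazole) binds one enantioface of the E-alkene; the trimethoxyphenyl group polarises the complex toward a benzylic cation at C2, so the phenol closes the ring by attack on C2 from the face opposite palladium (a syn insertion is geometrically excluded for this 5-endo closure), which sets C2 and places palladium on C3 trans to the aryl group; the bidentate ligand plus bound CO leave no free cis site for β-hydride elimination to the benzofuran, so CO insertion with retention and methanolysis give the trans ester, and benzoquinone returns zerovalent palladium to divalent palladium. Closest known reaction types: Semmelhack-type intramolecular alkoxycarbonylation, the enantioselective phenol Wacker–carbonylation–methoxylation that gives chromans with Pd(OCOCF3)2 and chiral bis(oxazolines), and the racemic 5-endo oxypalladation of 2-hydroxystilbenes that ends in 2-arylbenzofurans.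

Step 5
Reactants: 6 methyl (2R,3R)-5-[(E)-3-methoxy-3-oxoprop-1-en-1-yl]-2-(3,4,5-trimethoxyphenyl)-2,3-dihydro-1-benzofuran-3-carboxylate
Product: 7 (E)-3-[(2R,3S)-3-(hydroxymethyl)-2-(3,4,5-trimethoxyphenyl)-2,3-dihydro-1-benzofuran-5-yl]prop-2-en-1-ol
Conditions: iBu2AlH (6 equiv), CH2Cl2, −78 °C to 0 °C; aq. potassium sodium tartrate work-up
Reagents that add atoms: none
Why: Ester reduction with DIBAL-H; both esters go to primary alcohols (1,2-reduction of the cinnamate gives the E-allylic alcohol), C2 is untouched and C3 keeps its trans (thermodynamic) arrangement at low temperature, the descriptor changing from 3R to 3S only through the priority change.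

**Compound list**
1 | methyl (E)-3-(4-hydroxyphenyl)prop-2-enoate | COC(=O)/C=C/c1ccc(O)cc1 | starting material
2 | methyl (E)-3-(4-hydroxy-3-iodophenyl)prop-2-enoate | COC(=O)/C=C/c1ccc(O)c(I)c1 | intermediate
3 | 3,4,5-trimethoxybenzaldehyde | COc1cc(C=O)cc(OC)c1OC | starting material
4 | 5-ethenyl-1,2,3-trimethoxybenzene | C=Cc1cc(OC)c(OC)c(OC)c1 | intermediate
5 | methyl (E)-3-{4-hydroxy-3-[(E)-2-(3,4,5-trimethoxyphenyl)ethenyl]phenyl}prop-2-enoate | COC(=O)/C=C/c1ccc(O)c(/C=C/c2cc(OC)c(OC)c(OC)c2)c1 | intermediate
6 | methyl (2R,3R)-5-[(E)-3-methoxy-3-oxoprop-1-en-1-yl]-2-(3,4,5-trimethoxyphenyl)-2,3-dihydro-1-benzofuran-3-carboxylate | COc1cc([C@@H]2Oc3ccc(/C=C/C(=O)OC)cc3[C@H]2C(=O)OC)cc(OC)c1OC | intermediate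
7 | (E)-3-[(2R,3S)-3-(hydroxymethyl)-2-(3,4,5-trimethoxyphenyl)-2,3-dihydro-1-benzofuran-5-yl]prop-2-en-1-ol | COc1cc([C@@H]2Oc3ccc(/C=C/CO)cc3[C@H]2CO)cc(OC)c1OC | target

**Step count**
Total steps: 5. Longest linear sequence: 4 steps (1 → 2 → 5 → 6 → 7, or 3 → 4 → 5 → 6 → 7).

**Three steps most likely to fail**

Step 4 (the new reaction). The C3–Pd intermediate has a syn hydrogen on C2, so β-hydride elimination to the aromatic 2-arylbenzofuran competes with CO insertion. The free phenol and alkene can also enter other CO pathways (cyclocarbonylation to a 3-arylcoumarin, bis-methoxycarbonylation), and the ee is unknown. C3 is the only acidic stereocentre and trans is the thermodynamic arrangement, so brief NaOMe/MeOH equilibration would correct any loss of trans selectivity without touching C2.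

Fallback with known chemistry, setting out from 4 (with 2) and coming back at 7: the C2–O bond is made first, intermolecularly, by iridium-catalysed asymmetric allylic etherification, and the ring is then closed by radical cyclisation. Cross-metathesis of 4 with (Z)-but-2-ene-1,4-diyl dimethyl dicarbonate (second-generation Hoveyda–Grubbs catalyst, CH2Cl2, 40 °C) gives (E)-3-(3,4,5-trimethoxyphenyl)prop-2-en-1-yl methyl carbonate F1. F1 and the lithium phenoxide of 2 (LiOtBu), with [Ir(cod)Cl]2 and a binaphthol-derived N,N-bis(1-phenylethyl)phosphoramidite (the ligand enantiomer that gives the R ether) in THF at 50 °C, give the branched ether methyl (E)-3-[3-iodo-4-{[(1R)-1-(3,4,5-trimethoxyphenyl)prop-2-en-1-yl]oxy}phenyl]prop-2-enoate F2. Bu3SnH and TEMPO in benzene at 70 °C bring about 5-exo-trig aryl radical cyclisation with TEMPO capture of the primary radical, to give methyl (E)-3-[(2R,3S)-3-{[(2,2,6,6-tetramethylpiperidin-1-yl)oxy]methyl}-2-(3,4,5-trimethoxyphenyl)-2,3-dihydro-1-benzofuran-5-yl]prop-2-enoate F3; the 2-aryl group steers the new C3 substituent trans, and the minor cis isomer is removed by chromatography. Zn in AcOH/THF/H2O cleaves the N–O bond to methyl (E)-3-[(2R,3S)-3-(hydroxymethyl)-2-(3,4,5-trimethoxyphenyl)-2,3-dihydro-1-benzofuran-5-yl]prop-2-enoate F4, and iBu2AlH (CH2Cl2, −78 °C) reduces the remaining ester to give 7.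

Step 3 (Heck coupling). A free ortho-iodophenol with an electron-rich styrene can give modest yields, some 1,1-diaryl regioisomer and styrene oligomers, and the cinnamate of 2 is a second, slower Heck acceptor.

Fallback, setting out from 4 (with 2) and coming back at 5: the stilbene bond is made by Suzuki–Miyaura coupling of a preformed alkenylboronate. Cross-metathesis of 4 with vinylboronic acid pinacol ester (second-generation Hoveyda–Grubbs catalyst, CH2Cl2, 40 °C) gives (E)-4,4,5,5-tetramethyl-2-[2-(3,4,5-trimethoxyphenyl)ethenyl]-1,3,2-dioxaborolane F5. Coupling of F5 with 2 (PdCl2(dppf), K2CO3, dioxane/H2O, 80 °C) gives 5 with the E geometry fixed by the boronate.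

Step 1 (iodination). Di-iodination or attack of the iodonium source on the p-hydroxystyrene-type alkene would lower the yield of 2.

Fallback, setting out from 1 and coming back at 5: the ortho carbon is introduced as an aldehyde and the stilbene is made by olefination, so 2, 4 and the Heck step are no longer needed. Magnesium-mediated ortho-formylation of 1 (MgCl2, Et3N, paraformaldehyde, MeCN, reflux) gives methyl (E)-3-(3-formyl-4-hydroxyphenyl)prop-2-enoate F6. Horner–Wadsworth–Emmons olefination of F6 with commercial diethyl (3,4,5-trimethoxybenzyl)phosphonate (NaH, 2.2 equiv, THF/DMF, 0 °C to rt) gives E-stilbene 5.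

**Further compounds**
F1 | step 4 | (E)-3-(3,4,5-trimethoxyphenyl)prop-2-en-1-yl methyl carbonate | COC(=O)OC/C=C/c1cc(OC)c(OC)c(OC)c1
F2 | step 4 | methyl (E)-3-[3-iodo-4-{[(1R)-1-(3,4,5-trimethoxyphenyl)prop-2-en-1-yl]oxy}phenyl]prop-2-enoate | C=C[C@@H](Oc1ccc(/C=C/C(=O)OC)cc1I)c1cc(OC)c(OC)c(OC)c1
F3 | step 4 | methyl (E)-3-[(2R,3S)-3-{[(2,2,6,6-tetramethylpiperidin-1-yl)oxy]methyl}-2-(3,4,5-trimethoxyphenyl)-2,3-dihydro-1-benzofuran-5-yl]prop-2-enoate | COc1cc([C@@H]2Oc3ccc(/C=C/C(=O)OC)cc3[C@H]2CON4C(C)(C)CCCC4(C)C)cc(OC)c1OC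
F4 | step 4 | methyl (E)-3-[(2R,3S)-3-(hydroxymethyl)-2-(3,4,5-trimethoxyphenyl)-2,3-dihydro-1-benzofuran-5-yl]prop-2-enoate | COc1cc([C@@H]2Oc3ccc(/C=C/C(=O)OC)cc3[C@H]2CO)cc(OC)c1OC
F5 | step 3 | (E)-4,4,5,5-tetramethyl-2-[2-(3,4,5-trimethoxyphenyl)ethenyl]-1,3,2-dioxaborolane | COc1cc(/C=C/B2OC(C)(C)C(C)(C)O2)cc(OC)c1OC
F6 | step 1 | methyl (E)-3-(3-formyl-4-hydroxyphenyl)prop-2-enoate | COC(=O)/C=C/c1ccc(O)c(C=O)c1
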